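| flask | substrate | coupling partner | temperature | remark | time |
|---|---|---|---|---|---|
| beta | 0.13 M | 1.2 equiv | 25 °C | run made earlier |  |
| epsilon | 0.30 M | 1.2 equiv | 50 °C | run made earlier |  |
| teal | 0.20 M | 1.20 equiv |  | at 30 °C throughout | 3.0 h |
| red | 0.20 M | 1.20 equiv |  | at 70 °C until 1.5 h, from then on at 30 °C | 3.0 h |

| run | time / h | intermediate / % | target / % |
|---|---|---|---|
| beta | 8.00 | 31.7 | 0.1 |
| beta | 20.0 | 48.4 | 2.1 |
| beta | 25.0 | 52.0 | 3.9 |
| beta | 40.0 | 55.4 | 5.9 |
| epsilon | 0.667 | 33.3 | 1.4 |
| epsilon | 2.00 | 46.7 | 6.5 |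
| epsilon | 4.00 | 43.0 | 12.5 |
| epsilon | 10.0 | 24.6 | 20.9 |

(standard deviation of a reading: 0.5 percentage points)

- the winner by amount of intermediate, in percent of the substrate charged; "neither" if no more than 2 percentage points parts them (teal / red / neither)
- how much intermediate is there at the end, in percent of the substrate charged: teal
- how much intermediate is there at the end, in percent of the substrate charged: red



1. Compare the flasks: teal stays at 30 °C, while red spends 1.5 h at 70 °C. Beta's readings of intermediate still rise at 40.0 h; epsilon's highest reading stands at 2.00 h. So find what balance a hot flask holds.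

2. Let s, i and b be substrate, intermediate and free coupling partner, as fractions of the substrate charged. Take s as the charge less i and target, and b as the partner charge less the same. Per molarity charged, i/(s·b) reads 18.8 M⁻¹ in beta at 40.0 h and 4.98 M⁻¹ in epsilon at 2.00 h.

3. Carry this along 1/T to 70 °C and multiply by 0.20 M. That gives 0.695 as the exponent and 0.396 as the result: the hot balance number, which I take as the i/(s·b) at which making and using of intermediate stand level in red's hot leg (a quasi-steady state).

4. Test it: one number is not enough, since s + i shrinks: target in epsilon grows from 6.5% to 20.9%. Target's gain per intermediate puts red's hot leg at 14.7 h of epsilon time, longer than epsilon's last reading. Epsilon's balance at that last reading gives s = 0.318, so let that reading stand in and take 0.436 as gone from s + i.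

5. With that, the number gives red s = 0.449 and i = 0.115 at the change.

6. First readings give the making constants 9.99 × 10⁻⁵ M⁻¹ s⁻¹ and 5.89 × 10⁻⁴ M⁻¹ s⁻¹, hence 1.46 × 10⁻⁴ M⁻¹ s⁻¹ at 30 °C. Reckon red's cold leg to end at 16.1%, and teal at 28.1%. My call: teal, higher by 12 percentage points.

The forecast gives neither, with teal 25.4% and red 25.5%: “The two are close, so neither wins”.

The flasks give teal: teal 28.7%, red 18.0%.

    intermediate → side product B (k = 1.30 × 10⁻⁴ s⁻¹, Ea = 119 kJ mol⁻¹)
    substrate + coupling partner ⇌ intermediate (K = 3.60 M⁻¹, k = 0.00260 M⁻¹ s⁻¹, Ea = 60.0 kJ mol⁻¹, ΔH = −37.0 kJ mol⁻¹)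
    intermediate ⇌ target + by-product (K = 0.180 M, k = 2.60 × 10⁻⁴ s⁻¹, Ea = 107 kJ mol⁻¹, ΔH = −22.0 kJ mol⁻¹)
    substrate + target → side product A (k = 0.00150 M⁻¹ s⁻¹, Ea = 85.0 kJ mol⁻¹)
    (constants at 70 °C)

At 1.50 h red held substrate 38.2% and intermediate 14.8%, so i/(s·b) stood at 0.583, above the 0.396 reckoned. In red's cold leg substrate went to 34.6%, intermediate rose to 18.0% and target ended at 16.7%.

Second flask: red with 3.00 equiv of coupling partner. Assuming red's loss 0.436 again, the number gives s = 0.295 and i = 0.269 at the change, an i/s of 0.912 against 0.256 reckoned for red. Computed, that flask ends with intermediate 23.4% and substrate 10.1%, an i/s of 2.32 against red's final 0.520, with target at 29.9%.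

The readings stem from a simulated flask for an exercise, noise included.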